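The plan rests on a de Mayo disconnection of the cycloheptane ring (C1, C5–C10). Its oxygens at C5 and C9 sit 1,4 across C1–C10, and the γ-lactone is cis-fused at C6–C7. Photochemical [2+2] addition of 2,3-dihydrofuran (C6, C7, C11, C12, O) to a 3-alkoxy-5-methylcyclopent-2-enone (C9, C8, C5, C1, C10) forms C5–C6 and C7–C8. Freeing the C5 cyclobutanol then cleaves C5–C8 by retro-aldol and expands the ring to the 1,4-dione. The precursor carries a hydrogenolysable, enantiopure 1-phenylethyl ether, so the two facial adducts are separable diastereomers, and C10 is set by equilibration on the rigid tricycle.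

Key step: step 3

Conventions: C14 is the methyl on C10 and C15 is the terminal methyl of the crotonoyl group, which therefore spans four carbons (C2, C3, C4, C15). α is the face of the seven-membered ring that bears the C6–O and C7–C11 bonds; β is the face of H6 and H7. In these terms 25 (1S,5S,6R,7S,9R,10S) has C1–OH α, C1–acyl β, C5–O β, C9–OH β and C10–CH3 α.

Assumption: the auxiliary in 4 reacts through its A(1,3)-minimised conformer, which leaves one face open; the two enantiomers of 1-phenylethanol are equally available, and step 1 starts from whichever exposes the C5-Re/C8-Re face.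

Design points:
- (a) Methylation of a vinylogous ester enolate cannot deliver one C10 configuration, so C10 is fixed after the cycloaddition.
- (b) No Lewis acid is used in step 3, because 5 polymerises cationically.
- (c) The C5 ketone of 9 is the more electrophilic one, so C9 is masked and not reduced first.
- (d) At C1, oxygen is introduced before carbon, because external reagents reach C1 from the β face, anti to C10–CH3.
- (e) C5–OH and C9–OH are both trans to C1–OH and are set by hydride delivery from that hydroxyl.

Step 1
Reactants: 1 cyclopentane-1,3-dione; 2 1-phenylethanol (enantiomer giving (5S)-7)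
Product: 3 3-(1-phenylethoxy)cyclopent-2-en-1-one
Conditions: PPh3, DIAD, THF, 0 °C to rt
Reagents that add atoms: none
Why: Mitsunobu O-alkylation of the acidic enol of 1 runs by SN2 at the carbinol carbon, so the alcohol gives the inverted ether without the acid that would ionise a secondary benzylic alcohol.

Step 2
Reactants: 3 3-(1-phenylethoxy)cyclopent-2-en-1-one
Product: 4 5-methyl-3-(1-phenylethoxy)cyclopent-2-en-1-one (both C10 epimers)
Conditions: LiN(iPr)2, THF, −78 °C; MeI, −78 to −20 °C
Reagents that add atoms: iodomethane, CI
Why: Kinetic α′-deprotonation of the vinylogous ester (Stork–Danheiser alkylation) gives the cross-conjugated enolate, which is methylated at C10; the remote auxiliary exerts no control, and both epimers are accepted because C10 is equilibrated in step 3.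

Step 3
Reactants: 4 5-methyl-3-(1-phenylethoxy)cyclopent-2-en-1-one; 5 2,3-dihydrofuran
Product: 7 cis-anti-cis tricyclic ketone with exo C10 methyl (5S 6R 7R 8R 10R), via C10-epimeric photoadducts 6 (not isolated)
Conditions: hν (300 nm, Pyrex), 5 (20 equiv), MeCN, −20 °C, Ar; evaporate; DBU (0.2 equiv), CH2Cl2, rt; separation on SiO2
Reagents that add atoms: none
Why: Excitation of 4 and intersystem crossing give the twisted triplet enone, which bonds to the electron-rich alkene of 5 to form a triplet 1,4-diradical that collapses to the cyclobutane after spin inversion; this is the enone–alkene [2+2] photocycloaddition that opens every de Mayo sequence of 1,3-dione enol derivatives. The only ring closed here is the four-membered ring C5–C6–C7–C8, closed by radical–radical recombination of that diradical (stepwise formal [2+2]); the seven-membered ring is not closed but uncovered in step 4. Head-to-tail orientation (C5 to the oxygen-bearing C6, C8 to C7) is required and follows from the polarity of the enol ether, whose nucleophilic carbon C7 pairs with the electron-poor α-carbon C8 of the excited enone, helped by the large excess of 5. C5/C8 and C6/C7 are cis because a cyclobutane cannot be trans-fused to these five-membered rings without prohibitive strain, and the tetrahydrofuran turns away from the cyclopentanone (cis-anti-cis) for steric reasons. The absolute sense comes from the 1-phenylethyl group, which with its carbinol C–H in the enone plane next to C8–H holds phenyl over one face, its configuration chosen so that 5 adds to the C5-Re/C8-Re face; the minor facial series is a diastereomer and is removed by chromatography. DBU then enolises only toward C10 (C8 is a cyclobutane bridgehead) and moves the methyl to the convex face, anti to the cyclobutane, which is the C10 configuration of the target.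

Step 4
Reactants: 7 cis-anti-cis tricyclic ketone
Product: 9 cis-fused tetrahydrofuran–cycloheptane-5,9-dione with C10–CH3 α (6R 7R 10R), via cyclobutanol 8 (not isolated)
Conditions: H2 (1 atm), Pd(OH)2/C, EtOAc, rt
Reagents that add atoms: none
Why: Hydrogenolysis of the benzylic C–O bond frees the tertiary cyclobutanol 8, a strained β-hydroxy ketone that undergoes retro-aldol cleavage of C5–C8 (second half of the de Mayo sequence) and merges the five- and four-membered rings into the cycloheptane-1,4-dione; C6, C7 and C10 are untouched because the enol forms toward C8.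

Step 5
Reactants: 9 tetrahydrofuran–cycloheptane-5,9-dione
Product: 10 cis-fused γ-lactone–cycloheptane-5,9-dione
Conditions: RuCl3·xH2O (5 mol %), NaIO4 (4 equiv), EtOAc/MeCN/H2O, rt
Reagents that add atoms: sodium periodate (oxygen relayed through RuO4), [Na+].[O-]I(=O)(=O)=O
Why: RuO4-mediated ether-to-lactone oxidation attacks C12, the only O–CH2 group, because the other ether position (C6–H) is tertiary and deactivated by the adjacent C5 ketone; it is placed here since no alkene, arene or free alcohol is present yet, and no stereocentre is touched.

Step 6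
Reactants: 10 γ-lactone–cycloheptane-5,9-dione
Product: 11 C9 ethylene ketal of 10 (C5 ketone free)
Conditions: (Me3SiOCH2)2 (1.2 equiv), Me3SiOTf (5 mol %), CH2Cl2, −78 to −30 °C; pyridine quench
Reagents that add atoms: 1,2-bis(trimethylsilyloxy)ethane, C[Si](C)(C)OCCO[Si](C)(C)C
Why: Noyori ketalisation (aprotic, kinetic) takes the more Lewis-basic C9 ketone, since an oxocarbenium ion at C5 is destabilised by the α-acyloxy group on C6 and C5 is screened by the ring fusion; the low temperature avoids enolisation, so C10 is kept.

Step 7
Reactants: 11 C9 ketal; 12 (E)-crotonic anhydride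
Product: 14 C1 (E)-crotonate of the C1/C5 acyloin (C1 epimers), via C1 acyloin 13 (not isolated)
Conditions: NaN(SiMe3)2 (1.1 equiv), THF, −78 °C; 2-(benzenesulfonyl)-3-phenyloxaziridine; then 12, DMAP (cat.), −78 to 0 °C
Reagents that add atoms: 2-(benzenesulfonyl)-3-phenyloxaziridine, O=S(=O)(N1OC1c1ccccc1)c1ccccc1
Why: Kinetic enolisation of the single free ketone at its only α-methylene group (C1; the tertiary C6–H is slower for a bulky amide base) and Davis hydroxylation give acyloin 13, whose alkoxide is esterified in the same flask; the C1 configuration is left open because C1 becomes planar again in step 8.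

Step 8
Reactants: 14 C1 crotonate
Product: 15 α-hydroxy-1,3-diketone (C1–OH α; C1–crotonoyl β; C5 ketone)
Conditions: LiN(SiMe3)2 (1.5 equiv), THF, −78 to −25 °C; AcOH, −78 °C
Reagents that add atoms: none
Why: Chan rearrangement (known for acyloxyacetates and for α-carbonate ketones): the C1 enolate of the α-acyloxy ketone adds 3-exo-trig to its own ester carbonyl and the oxirane alkoxide reopens with the acyl group on carbon; the acyl carbon swings to the β face, anti to the pseudo-axial C10 methyl, which leaves the oxygen α and sets C1, while enolisation toward C6 has no productive outlet and reverts through amine-mediated proton exchange.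

Step 9
Reactants: 15 α-hydroxy-1,3-diketone
Product: 16 triol (C1–OH α; C5–OH β; C2 carbinol as epimers)
Conditions: Me4NBH(OAc)3 (8 equiv), MeCN/AcOH, −30 to 0 °C
Reagents that add atoms: none
Why: Saksena–Evans hydroxyl-directed reduction: the α-oriented C1–OH binds boron and hands hydride to the adjacent C5 ketone from the α face, giving the trans-diol with C5–OH β, and the same delivery reduces the C2 ketone 1,2 to an allylic carbinol of irrelevant configuration, parked at this level so that no enolisable ketone interferes in step 11; lactone and ketal are inert to the triacetoxyborohydride.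

Step 10
Reactants: 16 triol
Product: 17 C2 tert-butyldimethylsilyl ether of 16
Conditions: tBuMe2SiCl (1.1 equiv), imidazole, DMF, 0 °C
Reagents that add atoms: tert-butyldimethylsilyl chloride, CC(C)(C)[Si](C)(C)Cl
Why: Sterically governed silylation: the allylic C2–OH has one small sp2 neighbour, whereas C5–OH lies between the quaternary C1 and the ring-fusion carbon C6 and C1–OH is tertiary, so only C2–OH is capped.

Step 11
Reactants: 17 C2 silyl ether
Product: 20 α-methylene lactone (C11=C13) with free C1–OH and C5–OH, via Mannich base 18 (not isolated), via trimethylammonium iodide 19 (not isolated)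
Conditions: LiN(iPr)2 (3.5 equiv), THF, −78 °C; CH2=NMe2+ I−, −78 to 0 °C; MeI, THF, rt; aq. NaHCO3/CH2Cl2, rt
Reagents that add atoms: N,N-dimethylmethyleneiminium iodide, C=[N+](C)C.[I-]; iodomethane, CI (its carbon stays only in 19)
Why: The lactone is now the only carbonyl group, so its lithium enolate (beside the two alkoxides) undergoes the Mannich reaction with Eschenmoser's salt at C11, and quaternisation followed by Hofmann-type β-elimination gives the exocyclic C11=C13 alkene, which erases the transient C11 centre.

Step 12
Reactants: 20 α-methylene lactone diol; 21 isovaleric anhydride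
Product: 22 C5 isovalerate of 20
Conditions: 21 (3 equiv), DMAP (0.3 equiv), Et3N, CH2Cl2, rt
Reagents that add atoms: none
Why: DMAP-catalysed acylation esterifies the only secondary hydroxyl (C5–OH) and leaves the tertiary C1–OH free; the C5–O bond is not broken, so the configuration is retained.

Step 13
Reactants: 22 C5 isovalerate
Product: 23 C9 ketone with free C1–OH and C2–OH
Conditions: aq. HF (48 %), MeCN, 0 °C to rt
Reagents that add atoms: water, O
Why: Aqueous HF cleaves the silyl ether and hydrolyses the dioxolane in one operation, while both esters, the α-methylene lactone and the allylic alcohol tolerate it; the short, cold exposure limits enolisation toward C10 and loss of the β-hydroxyl at C1.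

Step 14
Reactants: 23 C9 ketone
Product: 24 C9 β-alcohol (C2 carbinol still as epimers)
Conditions: Me4NBH(OAc)3 (5 equiv), MeCN/AcOH, −30 °C
Reagents that add atoms: none
Why: Saksena–Evans 1,3-anti reduction of a β-hydroxy ketone: boron bound to the α C1–OH delivers hydride to C9 through a six-membered transition state from the α face, so C9–OH emerges β (anti to C1–OH and trans to the C10 methyl); the isolated ester and the conjugated lactone are not reduced.

Step 15
Reactants: 24 C9 β-alcohol
Product: 25 CNP0186412.1
Conditions: MnO2 (activated, excess), CH2Cl2, rt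
Reagents that add atoms: none
Why: MnO2 oxidises only the allylic C2 carbinol (both epimers converge) to the (E)-enone and leaves the saturated secondary C9–OH and the tertiary C1–OH untouched, which completes 25.

Compound list
1 | cyclopentane-1,3-dione | O=C1CCC(=O)C1 | starting material
2 | 1-phenylethanol (one enantiomer; auxiliary configuration not encoded in any SMILES) | CC(O)c1ccccc1 | starting material
3 | 3-(1-phenylethoxy)cyclopent-2-en-1-one | O=C1C=C(OC(C)c2ccccc2)CC1 | intermediate
4 | 5-methyl-3-(1-phenylethoxy)cyclopent-2-en-1-one, both C10 epimers | O=C1C=C(OC(C)c2ccccc2)CC1C | intermediate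
5 | 2,3-dihydrofuran | C1=COCC1 | starting material
6 | head-to-tail cis-anti-cis photoadducts, epimeric at C10 | O=C1C(C)C[C@@]2(OC(C)c3ccccc3)[C@@H]4OCC[C@@H]4[C@@H]12 | intermediate
7 | tricyclic ketone: cyclobutane C5–C6–C7–C8 cis-fused to the cyclopentanone (C5/C8) and, anti to it, to the tetrahydrofuran (C6/C7); C5–O-(1-phenylethyl); C10 methyl exo | O=C1[C@H](C)C[C@@]2(OC(C)c3ccccc3)[C@@H]4OCC[C@@H]4[C@@H]12 | intermediate
8 | C5 cyclobutanol from 7 | O=C1[C@H](C)C[C@@]2(O)[C@@H]3OCC[C@@H]3[C@@H]12 | intermediate
9 | cis-fused tetrahydrofuran–cycloheptane-5,9-dione, C10–CH3 α ((3aR,6R,8aR)-6-methylhexahydro-2H-cyclohepta[b]furan-5,8-dione) | O=C1C[C@@H](C)C(=O)C[C@H]2CCO[C@@H]12 | intermediate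
10 | cis-fused γ-lactone–cycloheptane-5,9-dione | O=C1C[C@@H](C)C(=O)C[C@H]2CC(=O)O[C@@H]12 | intermediate
11 | C9 ethylene ketal of 10 | O=C1C[C@@H](C)C2(OCCO2)C[C@H]3CC(=O)O[C@@H]13 | intermediate
12 | (E)-crotonic anhydride | C/C=C/C(=O)OC(=O)/C=C/C | starting material
13 | C1-hydroxy C5-ketone (acyloin), C1 epimers | O=C1C(O)[C@@H](C)C2(OCCO2)C[C@H]3CC(=O)O[C@@H]13 | intermediate
14 | C1 (E)-crotonate of 13, C1 epimers | O=C1C(OC(=O)/C=C/C)[C@@H](C)C2(OCCO2)C[C@H]3CC(=O)O[C@@H]13 | intermediate
15 | α-hydroxy-1,3-diketone, C1–OH α, C1–(E)-crotonoyl β | O=C1[C@](O)(C(=O)/C=C/C)[C@@H](C)C2(OCCO2)C[C@H]3CC(=O)O[C@@H]13 | intermediate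
16 | triol, C1–OH α, C5–OH β, C2 carbinol epimers | O[C@@H]1[C@](O)(C(O)/C=C/C)[C@@H](C)C2(OCCO2)C[C@H]3CC(=O)O[C@@H]13 | intermediate
17 | C2 tert-butyldimethylsilyl ether of 16 | O[C@@H]1[C@](O)(C(O[Si](C)(C)C(C)(C)C)/C=C/C)[C@@H](C)C2(OCCO2)C[C@H]3CC(=O)O[C@@H]13 | intermediate
18 | C11 (dimethylamino)methyl lactone | O[C@@H]1[C@](O)(C(O[Si](C)(C)C(C)(C)C)/C=C/C)[C@@H](C)C2(OCCO2)C[C@H]3C(CN(C)C)C(=O)O[C@@H]13 | intermediate
19 | C11 (trimethylammonio)methyl lactone iodide | O[C@@H]1[C@](O)(C(O[Si](C)(C)C(C)(C)C)/C=C/C)[C@@H](C)C2(OCCO2)C[C@H]3C(C[N+](C)(C)C)C(=O)O[C@@H]13.[I-] | intermediate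
20 | α-methylene lactone, C1–OH and C5–OH free | O[C@@H]1[C@](O)(C(O[Si](C)(C)C(C)(C)C)/C=C/C)[C@@H](C)C2(OCCO2)C[C@H]3C(=C)C(=O)O[C@@H]13 | intermediate
21 | isovaleric anhydride | CC(C)CC(=O)OC(=O)CC(C)C | starting material
22 | C5 isovalerate of 20 | CC(C)CC(=O)O[C@@H]1[C@](O)(C(O[Si](C)(C)C(C)(C)C)/C=C/C)[C@@H](C)C2(OCCO2)C[C@H]3C(=C)C(=O)O[C@@H]13 | intermediate
23 | C9 ketone, C1–OH and C2–OH free | CC(C)CC(=O)O[C@@H]1[C@](O)(C(O)/C=C/C)[C@@H](C)C(=O)C[C@H]2C(=C)C(=O)O[C@@H]12 | intermediate
24 | C9 β-alcohol, C2 carbinol epimers | CC(C)CC(=O)O[C@@H]1[C@](O)(C(O)/C=C/C)[C@@H](C)[C@H](O)C[C@H]2C(=C)C(=O)O[C@@H]12 | intermediate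
25 | CNP0186412.1 (1S,5S,6R,7S,9R,10S) | C=C1C(=O)O[C@@H]2[C@H]1C[C@@H](O)[C@H](C)[C@@](O)(C(=O)/C=C/C)[C@H]2OC(=O)CC(C)C | target

Total step count: 15. Longest linear sequence: 15 steps (1 to 25); 2, 5, 12 and 21 are bought.

Steps most likely to fail

Step 3. The auxiliary may discriminate poorly between the two enone faces, the two adduct series may co-elute, and head-to-tail regioselectivity may erode. The fallback keeps the same photochemical bond set but takes the absolute configuration from a classical resolution; it sets out from 1 and returns at 9. Compound 1 is condensed with benzyl alcohol (TsOH, toluene, water separator) to 3-(benzyloxy)cyclopent-2-en-1-one F1. This is methylated as in step 2 to racemic 3-(benzyloxy)-5-methylcyclopent-2-en-1-one F2. Irradiation with 5 and equilibration with DBU as in step 3 give the racemic benzyl-protected tricyclic ketone F3. Its C9 ketone is ketalised with (R,R)-hydrobenzoin (bis-trimethylsilyl ether, Me3SiOTf, CH2Cl2). The two diastereomeric ketals are separated by crystallisation or chromatography to give the hydrobenzoin ketal of the required enantiomer F4. H2 over Pd(OH)2/C then removes the benzyl ether and the benzylic ketal together, and the liberated 8 opens to 9.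

Step 8. Enolisation at C6 or γ-deprotonation of the crotonate may outrun enolisation at C1 and lead to acyl scrambling instead of the O-to-C shift. The fallback builds the same carbon–carbon bond intermolecularly and adds oxygen afterwards; it sets out from 11 and returns at 15. The kinetic lithium enolate of 11 (LiN(iPr)2, THF, −78 °C) is added to (E)-crotonaldehyde to give the C1 aldol adduct F5. Dess–Martin periodinane oxidises it to the 2-crotonoyl ketone F6. The sodium enolate of F6 is hydroxylated with an enantiopure (8,8-dichlorocamphorylsulfonyl)oxaziridine. Here the substrate bias (attack anti to C10–CH3) works against the required α-hydroxylation, so reagent control and chromatographic removal of the C1 epimer are relied on to reach 15.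

Step 6. Discrimination between the two ketones may be insufficient, or C10 may epimerise under acid. The fallback uses the reactivity difference in the opposite sense; it sets out from 10 and returns at 11. A limiting amount of NaBH4 (MeOH/CH2Cl2, −78 °C) reduces the more electrophilic α-acyloxy ketone to the C5 alcohol F7. The single remaining ketone is ketalised under the conditions of step 6 (an adventitious trimethylsilyl ether is lost on work-up) to the hydroxy ketal F8. Dess–Martin periodinane restores the C5 ketone of 11.

Further compounds
F1 | step 3 | 3-(benzyloxy)cyclopent-2-en-1-one | O=C1C=C(OCc2ccccc2)CC1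
F2 | step 3 | rac-3-(benzyloxy)-5-methylcyclopent-2-en-1-one | O=C1C=C(OCc2ccccc2)CC1C
F3 | step 3 | rac-benzyl-protected cis-anti-cis tricyclic ketone, C10 methyl exo (one enantiomer drawn) | O=C1[C@H](C)C[C@@]2(OCc3ccccc3)[C@@H]4OCC[C@@H]4[C@@H]12
F4 | step 3 | C9 (R,R)-hydrobenzoin ketal of the required enantiomer of F3 | C16(O[C@H](c7ccccc7)[C@@H](c8ccccc8)O6)[C@H](C)C[C@@]2(OCc3ccccc3)[C@@H]4OCC[C@@H]4[C@@H]12
F5 | step 8 | C1 aldol adduct of 11 with (E)-crotonaldehyde (C1 and C2 epimers) | O=C1C(C(O)/C=C/C)[C@@H](C)C2(OCCO2)C[C@H]3CC(=O)O[C@@H]13
F6 | step 8 | C1 (E)-crotonoyl C5-ketone (1,3-diketone) | O=C1C(C(=O)/C=C/C)[C@@H](C)C2(OCCO2)C[C@H]3CC(=O)O[C@@H]13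
F7 | step 6 | C5 alcohol, C9 ketone (C5 epimers) | OC1C[C@@H](C)C(=O)C[C@H]2CC(=O)O[C@@H]12
F8 | step 6 | C5 alcohol, C9 ethylene ketal (C5 epimers) | OC1C[C@@H](C)C2(OCCO2)C[C@H]3CC(=O)O[C@@H]13
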